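## Retrosynthetic overview
1. The target is the isobutyrate ester of (S)-alkannin, so the last step is a chemoselective Steglich esterification of the secondary carbinol. The peri-phenols are H-bonded to the quinone C=O and stay untouched.
2. (S)-Alkannin comes from mild oxidation of its leuco adduct. That adduct comes from an enantioselective Marschalk-type hydroxyalkylation of leuco-naphthazarin (made in situ from naphthazarin) with 4-methylpent-3-enal. This is the key step: it is metal-free, uses a chiral phosphoric acid, and sets the only stereocenter.
3. Naphthazarin is purchased, so no ring is formed. The aldehyde comes from the commercial alcohol 4-methylpent-3-en-1-ol by oxidation.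

Assumptions: naphthazarin (**3**) and 4-methylpent-3-en-1-ol (**1**) are purchasable. The sense of induction cannot be predicted, so the enantiomer of TRIP (**5**) is chosen to deliver the (S)-carbinol.

## Route

**Step 1**
Reactants: **1** 4-methylpent-3-en-1-ol
Product: **2** 4-methylpent-3-enal
Conditions: Dess–Martin periodinane, NaHCO3, CH2Cl2, 0 °C → rt, 1 h; then wash with aq. Na2S2O3/NaHCO3, dry (Na2SO4), keep as a cold CH2Cl2 solution
Reagents that add atoms: none
Why: Dess–Martin oxidation of a primary alcohol. The NaHCO3 buffer and the reductive wash prevent acid-promoted isomerization of the β,γ-alkene into conjugation and remove iodine(III/V) residues that would oxidize the Hantzsch ester in step 2. No stereocenter is formed.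

**Step 2**
Reactants: **2** 4-methylpent-3-enal (1.0 equiv, limiting); **3** naphthazarin (1.5 equiv); **4** Hantzsch ester (1.5 equiv); **5** TRIP (10 mol%) of the required handedness
Product: **6** (S)-leuco-alkannin, (S)-2-(1-hydroxy-4-methylpent-3-en-1-yl)naphthalene-1,4,5,8-tetraol
Conditions: **5** (10 mol%), toluene/CH2Cl2 4:1, Ar, dark, −20 °C, 48 h; then filter through a short silica plug under N2 and use the crude product directly
Reagents that add atoms: none (**4** supplies only H)
Why: Proposed new method: asymmetric Marschalk-type hydroxyalkylation in which **4** reduces **3** to leuco-naphthazarin, whose keto/ene-diol tautomer is a C2 carbon nucleophile. The bifunctional phosphoric acid binds the aldehyde C=O through P–OH and the enol OH through P=O, so the bulky 2,4,6-triisopropylphenyl groups fix the aldehyde face in a closed aldol-type transition state that forms the (S) carbinol. Tautomerization then re-aromatizes the ring to **6**. The closest known reactions are the base-mediated Marschalk hydroxyalkylation of leucoanthraquinones and phosphoric-acid-catalyzed aldol and Friedel–Crafts hydroxyalkylations of enols and naphthols with aldehydes. Excess **3** suppresses double addition, and the low temperature and absence of base disfavor dehydration to the o-quinone methide.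

**Step 3**
Reactants: **6** crude (S)-leuco-alkannin
Product: **7** (S)-alkannin
Conditions: Ag2O (4 equiv), Na2SO4, CH2Cl2, 0 °C, 15 min; filter, then chromatograph
Reagents that add atoms: none
Why: Mild Ag(I) two-electron oxidation of the tetrahydroxynaphthalene to the naphthazarin. The excess Ag2O also reoxidizes leftover leuco-**3** to recoverable **3**. The carbinol, the trisubstituted alkene and the stereocenter are unaffected because no strong acid or base is present.

**Step 4**
Reactants: **7** (S)-alkannin; **8** isobutyric acid
Product: **9** isobutyryl alkannin (target)
Conditions: **8** (1.5 equiv), EDC·HCl (1.5 equiv), DMAP (0.1 equiv), CH2Cl2, 0 °C, 2 h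
Reagents that add atoms: isobutyric acid (**8**), CC(C)C(=O)O, which delivers the isobutyryl group
Why: Steglich esterification. The peri-phenols are H-bonded to the quinone C=O and are not acylated, so only the free secondary alcohol reacts. The carbinol stereocenter is not touched, and the mild, low-temperature conditions avoid epimerization.

## Compound list
1 | 4-methylpent-3-en-1-ol | CC(C)=CCCO | starting material
2 | 4-methylpent-3-enal | CC(C)=CCC=O | intermediate
3 | naphthazarin (5,8-dihydroxy-1,4-naphthoquinone) | O=C1C=CC(=O)c2c(O)ccc(O)c12 | starting material
4 | Hantzsch ester (diethyl 2,6-dimethyl-1,4-dihydropyridine-3,5-dicarboxylate) | CCOC(=O)C1=C(C)NC(C)=C(C1)C(=O)OCC | starting material (reductant)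
5 | TRIP, 3,3'-bis(2,4,6-triisopropylphenyl)-1,1'-binaphthyl-2,2'-diyl hydrogen phosphate (one enantiomer; the SMILES carries no axial descriptor) | O=P1(O)Oc2c(-c3c(C(C)C)cc(C(C)C)cc3C(C)C)cc3ccccc3c2-c2c(O1)c(-c1c(C(C)C)cc(C(C)C)cc1C(C)C)cc1ccccc12 | starting material (chiral phosphoric acid catalyst)
6 | (S)-leuco-alkannin | CC(C)=CC[C@H](O)c1cc(O)c2c(O)ccc(O)c2c1O | intermediate
7 | (S)-alkannin | CC(C)=CC[C@H](O)C1=CC(=O)c2c(O)ccc(O)c2C1=O | intermediate
8 | isobutyric acid | CC(C)C(=O)O | starting material
9 | isobutyryl alkannin | CC(C)=CC[C@H](OC(=O)C(C)C)C1=CC(=O)c2c(O)ccc(O)c2C1=O | target

## Totals
- Total steps: 4.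
- Longest linear sequence: 4 steps from **1**, or 3 steps from naphthazarin (**3**).

## Three steps most likely to fail

1. **Step 2 (the proposed new step).** The risks are poor ee or regioselectivity, double addition, and dehydration of the electron-rich benzylic alcohol to the o-quinone methide, which the Hantzsch ester would reduce to the deoxy compound.
   - Fallback, using known chemistry:
     1. Reduce and permethylate naphthazarin to 1,4,5,8-tetramethoxynaphthalene, then brominate at C2.
     2. Do Li–Br exchange and add to the Weinreb amide of 4-methylpent-3-enoic acid to give the aryl ketone.
     3. Reduce with a CBS oxazaborolidine and borane, choosing the CBS enantiomer that gives (S).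
     4. Acylate the carbinol with isobutyric acid, then do CAN oxidative demethylation to the 5,8-dimethoxyquinone and BCl3 cleavage of the peri-methyl ethers at −78 °C.

2. **Step 3.** The leuco adduct may dehydrate on handling or epimerize under the slightly basic Ag2O conditions.
   - Fallback: change the order of operations.
     1. Peracylate the crude leuco adduct with isobutyric anhydride/DMAP.
     2. Selectively cleave the four aryl isobutyrates with NH3/MeOH, since aryl esters are far more labile than the secondary alkyl ester.
     3. Oxidize the resulting hydroquinone ester with Ag2O.
   - The benzylic oxygen is then acylated and cannot ionize to the quinone methide.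

3. **Step 4.** The carbinol next to the quinone can epimerize or eliminate with DMAP, and phenolic acylation is possible.
   - Fallback: enzymatic acylation of **7** with vinyl isobutyrate and immobilized CAL-B in MTBE at rt. This is neutral and chemoselective for the secondary alcohol.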